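**Strategy.** The plan traces the C3'–Br/C4'–Cl pair of the cyclohexane back to the isomer with the halogens exchanged: bromine on tertiary C4' and chlorine on C3', both axial. On heating, the two halogens swap positions across the C3'–C4' bond and both carbons invert. One operation therefore gives the diequatorial bromide and chloride with an axial C4' methyl, an array that diaxial additions and epoxide openings cannot deliver. The feature exploited is the equatorial oxanyl group on C1', which locks the chair so that the C4'–Br and C3'–Cl bonds are antiperiplanar. The precursor comes from (R)-limonene through (+)-α-bisabolol, bromoetherification to the oxane, and rule-obeying diaxial steps on the ring alkene.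

Key step: step 10

Remark on the chemistry: oxane atoms are O1 and C2–C6, and cyclohexane atoms are C1'–C6' with C1' bonded to C2. "Syn" and "anti" name the cyclohexane faces relative to the C1' substituent, which is assumed to stay equatorial throughout.

Step 1
Reactants: 1 (R)-(+)-limonene
Product: 4 (R)-p-mentha-1,8-dien-10-ol, via limonen-10-yllithium 2 (not isolated), via dimethyl limonen-10-ylboronate 3 (not isolated)
Conditions: n-BuLi, TMEDA, hexane, rt; B(OMe)3, THF, −78 °C to rt; 30% H2O2, aq NaOH, 0 °C
Reagents that add atoms: hydrogen peroxide, OO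
Why: Kinetic allylic lithiation by n-BuLi·TMEDA removes an isopropenyl methyl proton, the 2-substituted allyl anion (equivalent termini) is borylated and oxidised at the C–B bond (lithiation–borylation–oxidation), and the ring stereocentre (future C1', R) is not part of the anion and is retained.

Step 2
Reactants: 4 (R)-p-mentha-1,8-dien-10-ol
Product: 5 [(2S)-2-[(1R)-4-methylcyclohex-3-en-1-yl]oxiran-2-yl]methanol
Conditions: Ti(OiPr)4 (10 mol%), L-(+)-diethyl tartrate (12 mol%), t-BuOOH, 4 Å MS, CH2Cl2, −20 °C
Reagents that add atoms: tert-butyl hydroperoxide, CC(C)(C)OO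
Why: Sharpless asymmetric epoxidation oxidises only the alkene of the allylic alcohol and leaves the isolated ring alkene alone, and the L-(+)-tartrate catalyst sets the 2S oxirane carbon (future C2 of the oxane) under reagent control, as it does for other 2-substituted allyl alcohols.

Step 3
Reactants: 5 [(2S)-2-[(1R)-4-methylcyclohex-3-en-1-yl]oxiran-2-yl]methanol
Product: 6 (2S)-2-[(1R)-4-methylcyclohex-3-en-1-yl]propane-1,2-diol
Conditions: LiAlH4, THF, 0 °C to rt; aq NaOH work-up
Reagents that add atoms: none
Why: Hydride reduction opens the 2,2-disubstituted oxirane by SN2 attack at its unsubstituted CH2, which turns that carbon into the methyl group and breaks no bond at the quaternary stereocentre.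

Step 4
Reactants: 6 (2S)-2-[(1R)-4-methylcyclohex-3-en-1-yl]propane-1,2-diol
Product: 8 (2S)-2-methyl-2-[(1R)-4-methylcyclohex-3-en-1-yl]oxirane, via monotosylate 7 (not isolated)
Conditions: TsCl (1.05 equiv), powdered KOH, THF, 0 °C to rt
Reagents that add atoms: none
Why: Selective sulfonylation of the primary hydroxyl followed by intramolecular Williamson closure by the tertiary alkoxide places the oxirane on the other CH2 arm, again with the stereocentre untouched.

Step 5
Reactants: 8 (2S)-2-methyl-2-[(1R)-4-methylcyclohex-3-en-1-yl]oxirane; 9 prenyl bromide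
Product: 11 (+)-α-bisabolol (2R,1'R), via prenylmagnesium bromide 10 (not isolated)
Conditions: 9 added slowly to Mg, THF, 0 °C; then CuI (10 mol%), 8, THF, −30 to 0 °C; aqueous work-up
Reagents that add atoms: prenyl bromide (9), CC(C)=CCBr
Why: Copper-catalysed opening of a terminal epoxide by an allylic Grignard reagent takes place at the oxirane CH2 and, with CuI present, through the primary terminus of the prenyl unit, which gives the linear homoprenyl chain with the carbinol centre retained.

Step 6
Reactants: 11 (+)-α-bisabolol; 12 N-bromosuccinimide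
Product: 13 (2R,5S)-5-bromo-2,6,6-trimethyl-2-[(1R)-4-methylcyclohex-3-en-1-yl]oxane
Conditions: NBS (1.0 equiv), (CF3)2CHOH, 4 Å MS, 0 °C, dark
Reagents that add atoms: N-bromosuccinimide (12), O=C1CCC(=O)N1Br
Why: In this bromoetherification bromonium formation is reversible and only the side-chain bromonium has the hydroxyl within reach, the ionising non-nucleophilic solvent favours Markovnikov 6-endo attack at the CMe2 carbon, and anti addition through a chair with the cyclohexenyl group equatorial and the C2 methyl axial places the C5 bromine equatorial (5S).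

Step 7
Reactants: 13 (2R,5S)-5-bromo-2,6,6-trimethyl-2-[(1R)-4-methylcyclohex-3-en-1-yl]oxane; 12 N-bromosuccinimide
Product: 15 (1S,4R,6R)-4-[(2R,5S)-5-bromo-2,6,6-trimethyloxan-2-yl]-1-methyl-7-oxabicyclo[4.1.0]heptane (epoxide syn to the oxanyl group), via diaxial bromohydrin 14 (not isolated)
Conditions: NBS, acetone/H2O, 0 °C; then aq NaOH, rt
Reagents that add atoms: water, O
Why: In bromohydrin formation only the anti-face bromonium can be opened by water at tertiary C4' in a way that is both Markovnikov and trans-diaxial (Fürst–Plattner), so 14 should carry an axial C4'–OH syn to the anchor and an axial C3'–Br, and Williamson closure then gives the syn epoxide while the equatorial C5 bromide lacks an antiperiplanar hydrogen and survives base.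

Step 8
Reactants: 15 syn epoxide
Product: 16 (1S,2S,4R)-4-[(2R,5S)-5-bromo-2,6,6-trimethyloxan-2-yl]-2-chloro-1-methylcyclohexan-1-ol
Conditions: LiCl, AcOH, THF, rt to 40 °C
Reagents that add atoms: lithium chloride, [Li+].[Cl-]
Why: In this nucleophilic epoxide opening under weak acid, sterics and the Fürst–Plattner rule both send chloride to secondary C3' from the anti face, which sets the axial 3'S chloride and frees the axial tertiary C4' alcohol, and the neopentyl-type C5 bromide does not exchange.

Step 9
Reactants: 16 diaxial chlorohydrin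
Product: 17 (2R,5S)-5-bromo-2-[(1R,3S,4S)-4-bromo-3-chloro-4-methylcyclohexyl]-2,6,6-trimethyloxane
Conditions: TMSBr (2.5 equiv), CH2Cl2, −30 to 0 °C
Reagents that add atoms: bromotrimethylsilane, C[Si](C)(C)Br
Why: This tertiary alcohol to bromide exchange is SN1 with neighbouring-group participation, in which the axial C3' chlorine is antiperiplanar to the leaving oxygen and covers the anti face as a chloriranium-like ion, so bromide should enter axially at C4' with net retention (4'S), while the ether oxygen between two quaternary carbons is too hindered to be silylated at this temperature.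

Step 10
Reactants: 17 (2R,5S)-5-bromo-2-[(1R,3S,4S)-4-bromo-3-chloro-4-methylcyclohexyl]-2,6,6-trimethyloxane
Product: 18 deoxycaespitol, (2R,5S)-5-bromo-2-[(1R,3R,4R)-3-bromo-4-chloro-4-methylcyclohexyl]-2,6,6-trimethyloxane
Conditions: MeNO2 (dilute), 2,6-di-tert-butyl-4-methylpyridine (0.1 equiv), 80–100 °C, dark, N2; chromatography, recovered 17 resubmitted
Reagents that add atoms: none
Why: The equatorial C1' oxanyl group freezes the chair in which C4'–Br and C3'–Cl are antiperiplanar, so on heating each halogen can slide to the neighbouring carbon on its own face (bromine syn to the oxanyl group, chlorine anti), either through one doubly bridged transition state or through a contact bromiranium chloride pair that collapses at the tertiary carbon. The closest known reaction is the thermal diaxial-to-diequatorial rearrangement of trans vicinal dihalides on steroid cyclohexane rings, a type-one dyotropic shift. No ring is closed and no carbon–carbon bond changes, because only C3'–Br and C4'–Cl form as C4'–Br and C3'–Cl break. Both new stereocentres follow from the stereospecific suprafacial course: inversion at C3' gives 3'R with equatorial bromine, and inversion at C4' gives 4'R with equatorial chlorine and axial methyl. The interchange must outrun loss of HBr, which the antiperiplanar alignment and bromine bridging favour, and it must end on the product side, where the stronger tertiary C–Cl bond and better solvation of the more polar diequatorial isomer in nitromethane have to outweigh the axial methyl. The C5 bromide has no vicinal halogen and no antiperiplanar hydrogen and should stay untouched, and the hindered pyridine only removes adventitious HBr.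

**Compound list**

1 | (R)-(+)-limonene | C=C(C)[C@@H]1CCC(C)=CC1 | starting material
2 | limonen-10-yllithium, [2-[(1R)-4-methylcyclohex-3-en-1-yl]prop-2-en-1-yl]lithium | [Li]CC(=C)[C@@H]1CCC(C)=CC1 | intermediate
3 | dimethyl [2-[(1R)-4-methylcyclohex-3-en-1-yl]prop-2-en-1-yl]boronate | COB(OC)CC(=C)[C@@H]1CCC(C)=CC1 | intermediate
4 | (R)-p-mentha-1,8-dien-10-ol, 2-[(1R)-4-methylcyclohex-3-en-1-yl]prop-2-en-1-ol | OCC(=C)[C@@H]1CCC(C)=CC1 | intermediate
5 | [(2S)-2-[(1R)-4-methylcyclohex-3-en-1-yl]oxiran-2-yl]methanol | OC[C@]1(CO1)[C@@H]2CCC(C)=CC2 | intermediate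
6 | (2S)-2-[(1R)-4-methylcyclohex-3-en-1-yl]propane-1,2-diol | C[C@@](O)(CO)[C@@H]1CCC(C)=CC1 | intermediate
7 | (2S)-2-hydroxy-2-[(1R)-4-methylcyclohex-3-en-1-yl]propyl 4-methylbenzenesulfonate | C[C@@](O)(COS(=O)(=O)c1ccc(C)cc1)[C@@H]2CCC(C)=CC2 | intermediate
8 | (2S)-2-methyl-2-[(1R)-4-methylcyclohex-3-en-1-yl]oxirane, (4R,8S)-limonene 8,9-oxide | C[C@@]1(CO1)[C@@H]2CCC(C)=CC2 | intermediate
9 | prenyl bromide, 1-bromo-3-methylbut-2-ene | CC(C)=CCBr | starting material
10 | prenylmagnesium bromide | CC(C)=CC[Mg]Br | intermediate
11 | (+)-α-bisabolol, (2R)-6-methyl-2-[(1R)-4-methylcyclohex-3-en-1-yl]hept-5-en-2-ol | C[C@@](O)(CCC=C(C)C)[C@@H]1CCC(C)=CC1 | intermediate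
12 | N-bromosuccinimide | O=C1CCC(=O)N1Br | starting material
13 | (2R,5S)-5-bromo-2,6,6-trimethyl-2-[(1R)-4-methylcyclohex-3-en-1-yl]oxane | CC1(C)O[C@@](C)([C@@H]2CCC(C)=CC2)CC[C@@H]1Br | intermediate
14 | (1S,2S,4R)-2-bromo-4-[(2R,5S)-5-bromo-2,6,6-trimethyloxan-2-yl]-1-methylcyclohexan-1-ol | CC1(C)O[C@@](C)([C@@H]2CC[C@](C)(O)[C@@H](Br)C2)CC[C@@H]1Br | intermediate
15 | (1S,4R,6R)-4-[(2R,5S)-5-bromo-2,6,6-trimethyloxan-2-yl]-1-methyl-7-oxabicyclo[4.1.0]heptane | CC1(C)O[C@@](C)([C@@H]2CC[C@]3(C)O[C@@H]3C2)CC[C@@H]1Br | intermediate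
16 | (1S,2S,4R)-4-[(2R,5S)-5-bromo-2,6,6-trimethyloxan-2-yl]-2-chloro-1-methylcyclohexan-1-ol | CC1(C)O[C@@](C)([C@@H]2CC[C@](C)(O)[C@@H](Cl)C2)CC[C@@H]1Br | intermediate
17 | (2R,5S)-5-bromo-2-[(1R,3S,4S)-4-bromo-3-chloro-4-methylcyclohexyl]-2,6,6-trimethyloxane | CC1(C)O[C@@](C)([C@@H]2CC[C@](C)(Br)[C@@H](Cl)C2)CC[C@@H]1Br | intermediate
18 | deoxycaespitol, (2R,5S)-5-bromo-2-[(1R,3R,4R)-3-bromo-4-chloro-4-methylcyclohexyl]-2,6,6-trimethyloxane | CC1(C)O[C@@](C)([C@@H]2CC[C@@](C)(Cl)[C@H](Br)C2)CC[C@@H]1Br | target

Total step count: 10. Longest linear sequence: 10 steps (1 to 18).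

**Steps most likely to fail**

**Step 10.**
- **Risk:** Loss of HBr from the axial tertiary bromide may outrun the interchange. The equilibrium may also stop short, because the axial methyl of the product costs about as much as the two axial halogens of 17.
- **Fallback:** It sets out from 13 and makes C4'–Cl by internal return on the face where it is needed.
  - OsO4 (cat.)/NMO dihydroxylates the ring alkene, and the anti-face cis-diol F1 is separated from its syn-face isomer.
  - SOCl2/Et3N gives the cyclic sulfite F2, and RuCl3 (cat.)/NaIO4 oxidises it to the cyclic sulfate F3.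
  - LiBr opens F3 by SN2 at secondary C3' with inversion, giving the lithium bromo sulfate F4 with equatorial bromine syn to the oxanyl group.
  - Dilute H2SO4 in wet THF hydrolyses F4 to the diequatorial bromohydrin F5.
  - SOCl2 without base in Et2O forms the tertiary chlorosulfite F6, which should collapse with retention (SNi) and return to the route at 18.

**Step 9.**
- **Risk:** Ionisation of the chlorine-deactivated tertiary alcohol may be slow. Dehydration and acid-induced opening of the di-tertiary ether, with scrambling at C2, could then compete.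
- **Fallback:** It sets out from 13 and reverses the order of halogen entry, so that bromine, the better neighbouring group, gives the assistance.
  - mCPBA gives, beside 15, the anti-face epoxide F7, which is separated.
  - For F7 the Markovnikov and Fürst–Plattner preferences coincide at C4', so LiBr/AcOH should give the diaxial tertiary-bromide bromohydrin F8.
  - Appel chlorination (PPh3, CCl4) of the axial C3' alcohol passes through the syn-face bromiranium ion. Chloride reopens this ion diaxially at C3' with net retention, which returns to the route at 17.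

**Step 6.**
- **Risk:** The ring alkene may capture bromonium, closure may be 5-exo instead of 6-endo, and facial selectivity at C5 may be incomplete.
- **Fallback:** It sets out from 8 and masks the ring alkene as the epoxide it must become anyway.
  - NBS in aqueous acetone gives the ring bromohydrin F9, and NaOH closes it to the diepoxide F10.
  - Prenylmagnesium bromide 10 with CuI at low temperature opens only the terminal oxirane at its CH2, giving the epoxy bisabolol F11. The hydroxyl of F11 cannot reach the backside of the syn epoxide.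
  - NBS in MeNO2 then closes the oxane on the only alkene left and returns to the route at 15. Any 5-exo isomer still has to be separated.

**Further compounds**

F1 | step 10 | (1R,2S,4R)-4-[(2R,5S)-5-bromo-2,6,6-trimethyloxan-2-yl]-1-methylcyclohexane-1,2-diol | CC1(C)O[C@@](C)([C@@H]2CC[C@@](C)(O)[C@@H](O)C2)CC[C@@H]1Br
F2 | step 10 | cyclic sulfite of F1 (both oxygens anti to the oxanyl group) | CC1(C)O[C@@](C)([C@@H]2CC[C@@]3(C)OS(=O)O[C@H]3C2)CC[C@@H]1Br
F3 | step 10 | cyclic sulfate of F1 | CC1(C)O[C@@](C)([C@@H]2CC[C@@]3(C)OS(=O)(=O)O[C@H]3C2)CC[C@@H]1Br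
F4 | step 10 | lithium (1R,2R,4R)-2-bromo-4-[(2R,5S)-5-bromo-2,6,6-trimethyloxan-2-yl]-1-methylcyclohexyl sulfate | [Li+].CC1(C)O[C@@](C)([C@@H]2CC[C@@](C)(OS(=O)(=O)[O-])[C@H](Br)C2)CC[C@@H]1Br
F5 | step 10 | (1R,2R,4R)-2-bromo-4-[(2R,5S)-5-bromo-2,6,6-trimethyloxan-2-yl]-1-methylcyclohexan-1-ol | CC1(C)O[C@@](C)([C@@H]2CC[C@@](C)(O)[C@H](Br)C2)CC[C@@H]1Br
F6 | step 10 | chlorosulfite of F5 | CC1(C)O[C@@](C)([C@@H]2CC[C@@](C)(OS(=O)Cl)[C@H](Br)C2)CC[C@@H]1Br
F7 | step 9 | (1R,4R,6S)-4-[(2R,5S)-5-bromo-2,6,6-trimethyloxan-2-yl]-1-methyl-7-oxabicyclo[4.1.0]heptane | CC1(C)O[C@@](C)([C@@H]2CC[C@@]3(C)O[C@H]3C2)CC[C@@H]1Br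
F8 | step 9 | (1S,2S,5R)-2-bromo-5-[(2R,5S)-5-bromo-2,6,6-trimethyloxan-2-yl]-2-methylcyclohexan-1-ol | CC1(C)O[C@@](C)([C@@H]2CC[C@](C)(Br)[C@@H](O)C2)CC[C@@H]1Br
F9 | step 6 | (1S,2S,4R)-2-bromo-1-methyl-4-[(2S)-2-methyloxiran-2-yl]cyclohexan-1-ol | C[C@@]1(CO1)[C@@H]2CC[C@](C)(O)[C@@H](Br)C2
F10 | step 6 | (1S,4R,6R)-1-methyl-4-[(2S)-2-methyloxiran-2-yl]-7-oxabicyclo[4.1.0]heptane | C[C@@]1(CO1)[C@@H]2CC[C@]3(C)O[C@@H]3C2
F11 | step 6 | (2R)-6-methyl-2-[(1S,4R,6R)-1-methyl-7-oxabicyclo[4.1.0]heptan-4-yl]hept-5-en-2-ol | C[C@@](O)(CCC=C(C)C)[C@@H]1CC[C@]2(C)O[C@@H]2C1
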